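# Total synthesis proposal for CNP0361406.2: double Michael annulation route

## The problem

The target is an ester of two closely related isopropyl-bearing carbocyclic halves. In the first half a cyclohexane (ring A) is trans-fused through C5a–C9a to a seven-membered lactone (ring B, 2-benzoxepine numbering) that carries a conjugated carboxylic acid on its C4=C5 alkene. The second half is a cyclohexene (ring C) whose 2-(hydroxymethyl)acrylate arm at C1' acylates the CH2OH group on C9 of ring A.

Ring A holds four contiguous stereocentres. C6 (isopropyl), C5a and C9a are all-trans and equatorial, and the quaternary carbinol C9 has an equatorial hydroxyl and an axial CH2O group. Ring C holds two (C1', C6', trans) of the same absolute sense as C5a/C6.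

The three tertiary centres of ring A are the thermodynamic arrangement and can control C9, because a C9 ketone flanked by them should be attacked axially by a small nucleophile. The absolute configuration of each half has to be brought in separately. Both trisubstituted alkenes must form with the ring carbon cis to the CH2O group.

The groups that will not survive rough treatment are:
- the β-hydroxy lactone (retro-aldol, dehydration);
- the two 2-(oxymethyl)acrylate units, which are Michael and SN2' acceptors and are ionized by zerovalent palladium;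
- the primary allylic alcohols;
- the C9a carboxyl, which closes a γ-lactone onto the C9 CH2OH group whenever both are free.

The key step rests on one feature: C6, C5a and C9a can each be the carbon α to a carbonyl group (acetyl as latent isopropyl, an ester as latent alkenyl arm, a β-keto ester spanning C9a and C9). Ring A is then the product of a double Michael annulation.

## Retrosynthesis

**Unmasking.** Target 36 is traced to 35, in which the C4 acid is a tert-butyl ester and the two ring C alcohols are TBS ethers. No skeletal bond is cut; one acid treatment is asked for at the end.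

**Ring B.** The C4=C5 alkene and the ester bond between the C1 carboxyl oxygen and C3 are cut, giving diene ester 34 and then acid 33 plus commercial tert-butyl 2-(bromomethyl)prop-2-enoate. Lactonization of a preformed arm would require a geometry-controlled olefination of a hindered C5a aldehyde and one more hydroxyl protecting group. Allylic lactonization has a five-membered competitor. Ring-closing metathesis can only give the seven-membered ring, and the ring fixes the alkene geometry. Precursor 33 is monocyclic.

**C9a carboxyl.** Acid 33 is traced through diol 31 to PMB ether 30, so the C9a carbon is carried as CH2OPMB. As an ester beside a C9 ketone it would make C9a–H acidic and quench any ylide. As a free acid beside the C9 epoxide it would close the γ-lactone. It is therefore oxidized only after the C9 CH2O group has been acylated.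

**Fragment union.** The CH2–O bond of the side-chain ester is cut: 30 comes from spiro-epoxide 16 and ring C acid 29 by carboxylate opening at the epoxide CH2. The cut is convergent, sets no stereocentre and frees the tertiary hydroxyl. Acylation of a preformed diol is one step longer and is kept as the reserve.

**C9.** Epoxide 16 comes from ketone 15 (one C–C bond to C9 from a sulfur ylide), and 15 from ketal 14. The forward reaction must add carbon axially; the all-equatorial neighbours ask for exactly that.

**Telling the two carboxyl carbons apart.** Vinyl alcohol 13 (parent of 14) comes from lactol 12 and lactone 11. Lactone 11 comes from acid ester 9, in which the C5a carboxyl is a free acid and the C9a carboxyl a methyl ester. Two simple alkyl esters could not be distinguished at this point. A benzyl ester on the C5a carbon solves this at no cost, because the hydrogenation that turns isopropenyl into isopropyl (8 to 9) also frees the acid. Compound 8 comes from 7 by ketalization and 7 from 6 by methylenation of the acetyl group.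

**Ring A (key step).** In 6 the bonds C9a–C5a and C6–C7 (target numbering) are cut, giving methyl 3-oxopent-4-enoate 2 and benzyl (2E)-4-oxopent-2-enoate 4, two five-carbon pieces from commercial 1 and 3. Against a cycloaddition of a diene, this cut places every stereocentre α to a carbonyl. One refinement is needed: only the β-keto ester carbon and the acetyl-bearing carbon may equilibrate. The ester-bearing carbon (future C5a) is set by the catalyst and must stay fixed, since free epimerization of all three centres would racemize the product. The forward reaction therefore has to be enantioselective in the first addition and mild enough in base to leave an ester α-carbon alone.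

**Ring C acid.** Acid 29 comes from ester 28 and diol 27, whose two CH2OH groups are cut back to the bromide and the triflate of 26 (twofold Stille coupling). The alkene of 26 is cut to aldehyde 25 (Wittig reaction of a bromo ylide, which places the ring cis to bromine). Aldehyde 25 comes from vinyl triflate 23, and 23 from (R)-cryptone 21 by conjugate addition with enolate trapping, which sets C1' trans to C6' and marks C3' regiospecifically. Cryptone 21 comes from keto aldehyde 19, made from 3-methylbutanal 17 and but-3-en-2-one 18. Although both halves share their configuration, degrading a ring A intermediate to ring C (loss of the C9a carbon and dehydration) would cost more steps than this eight-step branch.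

## Roads not taken

**Alternative 1:** Stereoconvergent palladium allylic lactonization of a Baylis–Hillman carbonate.
- Cut: the bond between the C1 carboxyl oxygen and C3 of ring B.
- Forward step: in Baylis–Hillman carbonate A1, Pd(PPh3)4 would ionize the carbonate and the C9a carboxylate would attack the CH2 terminus of the allyl unit, giving bicyclic acetonide A2 with the alkene in place.
- Merits: ring B closes in one step from an acrylate adduct, both carbinol epimers of A1 converge, and no high dilution is needed.
- Weak points: the carboxylate can also attack the internal allyl carbon and close a five-membered lactone, which is kinetically favoured. The Baylis–Hillman reaction that makes A1 must take place on a hindered aldehyde flanked by two substituted ring carbons. The product type is itself an allylic ester that zerovalent palladium ionizes, so ring C could only be attached afterwards. The plan is silent on how the ring A stereotriad and its absolute configuration arise.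
- Comparison: as a ring B closure it is one step shorter than the chosen esterification and metathesis (steps 24 and 25). The chosen plan sets against this a ring closure with no five- versus seven-membered choice, and a solution for ring A.

**Alternative 2:** Transannular Tsuji–Trost reaction in an eleven-membered keto-lactone.
- Cut: the fusion bond C5a–C9a.
- Forward step: in macrocycle A3, Pd(PPh3)4 would ionize the allylic carbonate and the keto-lactone enolate carbon would attack the allyl terminus across the ring, giving β-keto lactone A4 with rings A and B formed at once.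
- Merits: topologically the most economical road; one step makes two rings and two stereocentres.
- Weak points: A3 needs an eleven-membered lactonization. Only the isopropyl carbon is there to control two new centres, through a macrocycle conformation that cannot be predicted with confidence. O-allylation competes. A4 still lacks the C9 carbon and hydroxyl, and its C9a–H is flanked by ketone and lactone, so a basic ylide would deprotonate rather than add.
- Comparison: the chosen plan is longer in ring formation, but every stereocentre has a named controlling element and the C9 chemistry is done while C9a carries no acidifying group.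

**Alternative 3:** Iminium-catalysed Diels–Alder reaction setting the ring A stereotriad.
- Cut: the bonds C9–C9a and C6–C5a.
- Forward step: dienyl acetate A5 and ethyl (2E)-4-oxobut-2-enoate A6 would combine under a chiral imidazolidinone salt to give cycloadduct A7.
- Merits: the isopropyl group is in place from the start. Four stereocentres arise in one step. The C9a carbon (aldehyde) and the C5a carbon (ester) are differentiated at once, which is better than the chosen route, where steps 4 to 9 are spent on making isopropyl and on telling two carboxyl groups apart.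
- Weak points: the relative configuration of A7 is kinetic (endo) and cannot correct itself. A7 is a β-acetoxy aldehyde, prone to loss of acetic acid toward a dienal and to epimerization at the formyl carbon. A diene with a branched terminus reacts slowly with iminium dienophiles. The acetoxy carbon must still be oxidized and the ring alkene reduced before the same C9 chemistry begins.
- Comparison: if it worked, the early part would be two or three steps shorter. The chosen plan sets against this stereocentres that converge by equilibration, commodity five-carbon building blocks, and a carboxylic acid intermediate (9) that allows resolution as a reserve.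

Key step: step 3

Assumption (step 3): one of the two pseudoenantiomeric thioureas is taken to deliver the enolate to the enone face that gives (1R)-6; which one is to be established on the first run.

Assumption (step 13): the (R)-configured prolinol ether is taken to give (2R)-19 by the usual enamine shielding model.

Abbreviations in names: Bn = benzyl; PMB = 4-methoxybenzyl; TBS = tert-butyl(dimethyl)silyl; Tf = trifluoromethanesulfonyl; "RC-acyl" = the (2E)-2-(TBSOCH2)-3-[(1R,6R)-3-(TBSOCH2)-6-(propan-2-yl)cyclohex-2-en-1-yl]prop-2-enoyl group of acid 29.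

## Route

Step 1
Reactants: 1 methyl 5-methoxy-3-oxopentanoate
Product: 2 methyl 3-oxopent-4-enoate
Conditions: TsOH·H2O (2 mol %), 120 °C, 60 mbar, distilled into a −78 °C receiver, used at once
Reagents that add atoms: none
Why: Acid-catalysed β-elimination of methanol from a β-methoxy ketone; distillation removes the polymerizable vinyl ketone from the acid as it forms.

Step 2
Reactants: 3 (2E)-4-oxopent-2-enoic acid
Product: 4 benzyl (2E)-4-oxopent-2-enoate
Conditions: BnBr, K2CO3, DMF, 0 °C → rt
Reagents that add atoms: benzyl bromide, BrCc1ccccc1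
Why: Carboxylate O-alkylation (SN2); the benzyl ester is chosen so that the carboxyl on the future C5a carbon can later be freed by hydrogenolysis beside a methyl ester.

Step 3
Reactants: 2 methyl 3-oxopent-4-enoate; 4 benzyl (2E)-4-oxopent-2-enoate
Product: 6 1-benzyl 2-methyl (1R,2S,6S)-6-acetyl-3-oxocyclohexane-1,2-dicarboxylate, via open-chain Michael adduct 5 (not isolated)
Conditions: 1-[3,5-bis(trifluoromethyl)phenyl]-3-(6'-methoxycinchonan-9-yl)thiourea (10 mol %, 9-epi-quinine or 9-epi-quinidine series, pseudoenantiomer giving (1R)-6), PhMe, −20 °C, 2 (1.3 equiv) added over 6 h; then Cs2CO3 (0.2 equiv), 0 °C → rt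
Reagents that add atoms: none
Why: Proposed new method: the quinuclidine nitrogen of the catalyst deprotonates the β-keto ester carbon of 2 while the thiourea hydrogen-bonds the ketone of 4, so the ion-paired enolate adds to the alkene carbon of 4 that is β to the ketone (the ester-bearing carbon); the closest known reaction types are the amine–thiourea-catalysed Michael–Michael annulation of vinyl β-keto esters with activated alkenes and the thiourea-catalysed addition of 1,3-dicarbonyl compounds to β-acyl acrylates, and the racemic carbonate-mediated annulation of 2 with activated enones is established. The acetyl enolate of adduct 5 then adds to the vinyl ketone terminus in a 6-endo-trig Michael closure that forms ring A, so the two new bonds are C2–C1 and C6–C5 of 6 (C9a–C5a and C6–C7 of the target). C1 (future C5a) is set by the catalyst in the first addition and, being α only to an ester, is not epimerized by carbonate. C2 (β-keto ester carbon) and C6 (α to the acetyl group) are set by equilibration to the all-equatorial trans,trans arrangement, which is the relative configuration of the target. The step needs regioselectivity (attack β to the ketone, secured by the acyl group as the stronger acceptor), chemoselectivity over self-condensation of 2 (slow addition keeps 2 dilute beside the doubly activated 4) and enantiofacial control from the catalyst. Carbonate is added only after the first addition so that it cannot open a racemic background path, and under base the ring ketone is masked as its β-keto ester enolate, which prevents aldol closure with the acetyl group.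

Step 4
Reactants: 6 1-benzyl 2-methyl (1R,2S,6S)-6-acetyl-3-oxocyclohexane-1,2-dicarboxylate
Product: 7 1-benzyl 2-methyl (1R,2S,6S)-3-oxo-6-(prop-1-en-2-yl)cyclohexane-1,2-dicarboxylate
Conditions: Ph3PCH3Br (2.6 equiv), KOtBu (2.5 equiv), THF, 0 °C; then 6, 0 °C → rt; aq NH4Cl
Reagents that add atoms: methyltriphenylphosphonium bromide, C[P+](c1ccccc1)(c1ccccc1)c1ccccc1.[Br-]
Why: Wittig methylenation of the methyl ketone; the first equivalent of ylide converts the β-keto ester into its enolate, which is inert to the ylide, so only the acetyl group is olefinated and the esters are untouched.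

Step 5
Reactants: 7 1-benzyl 2-methyl (1R,2S,6S)-3-oxo-6-(prop-1-en-2-yl)cyclohexane-1,2-dicarboxylate
Product: 8 7-benzyl 6-methyl (6S,7R,8S)-8-(prop-1-en-2-yl)-1,4-dioxaspiro[4.5]decane-6,7-dicarboxylate
Conditions: TMSOCH2CH2OTMS (3 equiv), TMSOTf (5 mol %), CH2Cl2, −78 → −20 °C; pyridine quench
Reagents that add atoms: 1,2-bis(trimethylsilyloxy)ethane, C[Si](C)(C)OCCO[Si](C)(C)C
Why: Noyori ketalization under aprotic conditions protects the ring ketone, removes the acidity of the adjacent methine and spares the 1,1-disubstituted alkene and both esters.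

Step 6
Reactants: 8 7-benzyl 6-methyl (6S,7R,8S)-8-(prop-1-en-2-yl)-1,4-dioxaspiro[4.5]decane-6,7-dicarboxylate
Product: 9 (6S,7R,8R)-6-(methoxycarbonyl)-8-(propan-2-yl)-1,4-dioxaspiro[4.5]decane-7-carboxylic acid
Conditions: H2 (1 atm), Pd/C (10 %), EtOAc, rt
Reagents that add atoms: none
Why: Catalytic hydrogenation saturates the isopropenyl group and hydrogenolyses the benzyl ester in one operation, so the two carboxyl carbons now differ as acid and methyl ester; the ketal is stable under neutral hydrogenation.

Step 7
Reactants: 9 (6S,7R,8R)-6-(methoxycarbonyl)-8-(propan-2-yl)-1,4-dioxaspiro[4.5]decane-7-carboxylic acid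
Product: 11 (3aR,7R,7aR)-4,4-(ethane-1,2-diyldioxy)-7-(propan-2-yl)hexahydro-2-benzofuran-1(3H)-one, via hydroxy acid 10 (not isolated)
Conditions: LiBH4 (3 equiv), MeOH (3 equiv), THF, 0 → 40 °C; 1 M HCl to pH 3, 0 °C; PPTS (5 mol %), PhMe, 60 °C
Reagents that add atoms: none
Why: Chemoselective borohydride reduction: LiBH4 reduces the methyl ester but not the lithium carboxylate, and on acidification hydroxy acid 10 closes the trans-fused γ-lactone, which fixes the C9a carbon at the alcohol level and the C5a carbon at the carboxyl level.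

Step 8
Reactants: 11 (3aR,7R,7aR)-4,4-(ethane-1,2-diyldioxy)-7-(propan-2-yl)hexahydro-2-benzofuran-1(3H)-one
Product: 12 (3aR,7R,7aR)-4,4-(ethane-1,2-diyldioxy)-7-(propan-2-yl)octahydro-2-benzofuran-1-ol (both C1 epimers)
Conditions: i-Bu2AlH (1.1 equiv), CH2Cl2, −78 °C; Rochelle salt work-up
Reagents that add atoms: none
Why: Low-temperature half-reduction of a γ-lactone stops at the aluminium hemiacetal, which gives the lactol on work-up.

Step 9
Reactants: 12 (3aR,7R,7aR)-4,4-(ethane-1,2-diyldioxy)-7-(propan-2-yl)octahydro-2-benzofuran-1-ol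
Product: 13 [(6R,7R,8R)-7-ethenyl-8-(propan-2-yl)-1,4-dioxaspiro[4.5]decan-6-yl]methanol
Conditions: Ph3PCH3Br (4 equiv), KOtBu (3.8 equiv), THF, 0 → 45 °C
Reagents that add atoms: methyltriphenylphosphonium bromide, C[P+](c1ccccc1)(c1ccccc1)c1ccccc1.[Br-]
Why: Wittig methylenation of the lactol through its open hydroxy aldehyde tautomer gives the vinyl group and the free CH2OH at once; if the formyl-bearing carbon epimerizes under the basic ylide it returns to the equatorial position between its two equatorial neighbours.

Step 10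
Reactants: 13 [(6R,7R,8R)-7-ethenyl-8-(propan-2-yl)-1,4-dioxaspiro[4.5]decan-6-yl]methanol
Product: 14 (6R,7R,8R)-7-ethenyl-6-{[(4-methoxyphenyl)methoxy]methyl}-8-(propan-2-yl)-1,4-dioxaspiro[4.5]decane
Conditions: NaH, PMBCl, Bu4N+ I− (cat.), DMF, 0 °C → rt
Reagents that add atoms: 4-methoxybenzyl chloride, COc1ccc(CCl)cc1
Why: Williamson etherification; the PMB ether survives acid hydrolysis of the ketal, the ylide and the coupling, and is later removed oxidatively beside silyl ethers.

Step 11
Reactants: 14 (6R,7R,8R)-7-ethenyl-6-{[(4-methoxyphenyl)methoxy]methyl}-8-(propan-2-yl)-1,4-dioxaspiro[4.5]decane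
Product: 15 (2R,3R,4R)-3-ethenyl-2-{[(4-methoxyphenyl)methoxy]methyl}-4-(propan-2-yl)cyclohexan-1-one
Conditions: PPTS (0.2 equiv), acetone–H2O (10:1), 55 °C
Reagents that add atoms: water, O
Why: Mild acetal hydrolysis that spares the PMB ether; C2 is again α to a ketone, so any C2 epimer carried from earlier steps converges on the all-equatorial ketone.

Step 12
Reactants: 15 (2R,3R,4R)-3-ethenyl-2-{[(4-methoxyphenyl)methoxy]methyl}-4-(propan-2-yl)cyclohexan-1-one
Product: 16 (3S,4R,5R,6R)-5-ethenyl-4-{[(4-methoxyphenyl)methoxy]methyl}-6-(propan-2-yl)-1-oxaspiro[2.5]octane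
Conditions: Me3S+ I−, n-BuLi, THF, −10 °C; then 15, −10 → 0 °C
Reagents that add atoms: trimethylsulfonium iodide, C[S+](C)C.[I-]
Why: Corey–Chaykovsky epoxidation: dimethylsulfonium methylide adds irreversibly and axially to the cyclohexanone, whose equatorial trajectory is hindered by the adjacent equatorial CH2OPMB group, and the betaine closes with loss of dimethyl sulfide. The result is an axial CH2 and an equatorial oxygen, the (3S) configuration required for C9, and addition to the ketone should outrun enolization and β-elimination of the alkoxide.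

Step 13
Reactants: 17 3-methylbutanal; 18 but-3-en-2-one
Product: 19 (2R)-5-oxo-2-(propan-2-yl)hexanal
Conditions: (R)-2-[methoxy(diphenyl)methyl]pyrrolidine (5 mol %), ethyl 3,4-dihydroxybenzoate (20 mol %), neat, 4 °C
Reagents that add atoms: none
Why: Enamine-catalysed Michael addition of an aldehyde to a vinyl ketone; the diphenyl(methoxy)methyl group shields one face of the E-enamine and so sets the stereocentre that becomes C6'.

Step 14
Reactants: 19 (2R)-5-oxo-2-(propan-2-yl)hexanal
Product: 21 (4R)-4-(propan-2-yl)cyclohex-2-en-1-one, via ketol 20 (not isolated)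
Conditions: LiOH (0.2 equiv), i-PrOH, rt
Reagents that add atoms: none
Why: Intramolecular aldol condensation of the methyl ketone onto the aldehyde followed by dehydration of ketol 20; the mild base and fast cyclization keep the α-stereocentre from epimerizing.

Step 15
Reactants: 21 (4R)-4-(propan-2-yl)cyclohex-2-en-1-one
Product: 23 (3R,4R)-3-ethenyl-4-(propan-2-yl)cyclohex-1-en-1-yl trifluoromethanesulfonate, via magnesium enolate 22 (not isolated)
Conditions: CH2=CHMgBr (1.5 equiv), CuBr·SMe2 (20 mol %), THF, −78 °C; then N-(5-chloropyridin-2-yl)bis(trifluoromethanesulfonyl)imide, −78 → 0 °C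
Reagents that add atoms: vinylmagnesium bromide, C=C[Mg]Br; N-(5-chloropyridin-2-yl)-1,1,1-trifluoro-N-(trifluoromethanesulfonyl)methanesulfonamide (Comins' reagent), Clc1ccc(N(S(=O)(=O)C(F)(F)F)S(=O)(=O)C(F)(F)F)nc1
Why: Copper-catalysed conjugate addition places the vinyl group anti to the neighbouring isopropyl group (C1' trans to C6'), and O-triflation of enolate 22 fixes the alkene regiospecifically between C2' and C3'.

Step 16
Reactants: 23 (3R,4R)-3-ethenyl-4-(propan-2-yl)cyclohex-1-en-1-yl trifluoromethanesulfonate
Product: 25 (3R,4R)-3-formyl-4-(propan-2-yl)cyclohex-1-en-1-yl trifluoromethanesulfonate, via diol 24 (not isolated)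
Conditions: OsO4 (2 mol %), NaIO4 (4 equiv), 2,6-lutidine (2 equiv), 1,4-dioxane–H2O (3:1), rt; crude aldehyde used directly
Reagents that add atoms: osmium tetroxide, O=[Os](=O)(=O)=O; sodium periodate, [Na+].[O-]I(=O)(=O)=O
Why: Lemieux–Johnson cleavage: dihydroxylation takes the monosubstituted vinyl group and leaves the electron-poor enol triflate alone; the lutidine buffer limits epimerization of the α-branched aldehyde.

Step 17
Reactants: 25 (3R,4R)-3-formyl-4-(propan-2-yl)cyclohex-1-en-1-yl trifluoromethanesulfonate
Product: 26 methyl (2Z)-2-bromo-3-[(1R,6R)-6-(propan-2-yl)-3-(trifluoromethanesulfonyloxy)cyclohex-2-en-1-yl]prop-2-enoate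
Conditions: Ph3P=C(Br)CO2Me (1.5 equiv), CH2Cl2, 0 °C → rt
Reagents that add atoms: methyl bromo(triphenyl-λ5-phosphanylidene)acetate, COC(=O)C(Br)=P(c1ccccc1)(c1ccccc1)c1ccccc1
Why: Wittig reaction of a stabilized α-bromo ylide, which places the ring carbon cis to bromine and trans to the ester (Z); the ylide is neutral and weakly basic, which suits the sensitive aldehyde.

Step 18
Reactants: 26 methyl (2Z)-2-bromo-3-[(1R,6R)-6-(propan-2-yl)-3-(trifluoromethanesulfonyloxy)cyclohex-2-en-1-yl]prop-2-enoate
Product: 27 methyl (2E)-2-(hydroxymethyl)-3-[(1R,6R)-3-(hydroxymethyl)-6-(propan-2-yl)cyclohex-2-en-1-yl]prop-2-enoate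
Conditions: Bu3SnCH2OH (2.6 equiv), Pd(PPh3)4 (10 mol %), LiCl (3 equiv), 1,4-dioxane, 95 °C
Reagents that add atoms: (tributylstannyl)methanol, CCCC[Sn](CCCC)(CCCC)CO
Why: Twofold Stille hydroxymethylation: the alkenyl bromide and the enol triflate both couple with retention, so the arm CH2OH ends cis to the ring carbon and the ring CH2OH arrives on C3'.

Step 19
Reactants: 27 methyl (2E)-2-(hydroxymethyl)-3-[(1R,6R)-3-(hydroxymethyl)-6-(propan-2-yl)cyclohex-2-en-1-yl]prop-2-enoate
Product: 28 methyl (2E)-2-(TBSOCH2)-3-[(1R,6R)-3-(TBSOCH2)-6-(propan-2-yl)cyclohex-2-en-1-yl]prop-2-enoate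
Conditions: TBSCl (2.5 equiv), imidazole (5 equiv), DMF, rt
Reagents that add atoms: tert-butyl(chloro)dimethylsilane, CC(C)(C)[Si](C)(C)Cl
Why: Standard silylation of two primary alcohols; the TBS ethers withstand saponification, the coupling and both later oxidations.

Step 20
Reactants: 28 methyl (2E)-2-(TBSOCH2)-3-[(1R,6R)-3-(TBSOCH2)-6-(propan-2-yl)cyclohex-2-en-1-yl]prop-2-enoate
Product: 29 (2E)-2-(TBSOCH2)-3-[(1R,6R)-3-(TBSOCH2)-6-(propan-2-yl)cyclohex-2-en-1-yl]prop-2-enoic acid
Conditions: LiOH·H2O (5 equiv), THF–MeOH–H2O (3:1:1), 45 °C; 1 M HCl to pH 4, 0 °C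
Reagents that add atoms: lithium hydroxide, [Li+].[OH-]
Why: Saponification of the conjugated methyl ester; primary TBS ethers are stable to hydroxide and to the brief mild acidification.

Step 21
Reactants: 16 (3S,4R,5R,6R)-5-ethenyl-4-{[(4-methoxyphenyl)methoxy]methyl}-6-(propan-2-yl)-1-oxaspiro[2.5]octane; 29 (2E)-2-(TBSOCH2)-3-[(1R,6R)-3-(TBSOCH2)-6-(propan-2-yl)cyclohex-2-en-1-yl]prop-2-enoic acid
Product: 30 [(1S,2R,3R,4R)-3-ethenyl-1-hydroxy-2-{[(4-methoxyphenyl)methoxy]methyl}-4-(propan-2-yl)cyclohexyl]methyl ester of acid 29 (RC-acyl ester)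
Conditions: 29 (1.2 equiv), Cs2CO3 (0.3 equiv), DMF, 85 °C
Reagents that add atoms: none
Why: Base-catalysed epoxide opening by a carboxylate: the caesium carboxylate attacks the CH2 terminus of the 2,2-disubstituted epoxide (SN2), so the quaternary carbinol keeps its configuration and the tertiary alkoxide released regenerates carboxylate from further acid.

Step 22
Reactants: 30 [(1S,2R,3R,4R)-3-ethenyl-1-hydroxy-2-{[(4-methoxyphenyl)methoxy]methyl}-4-(propan-2-yl)cyclohexyl]methyl RC-acyl ester
Product: 31 [(1S,2R,3R,4R)-3-ethenyl-1-hydroxy-2-(hydroxymethyl)-4-(propan-2-yl)cyclohexyl]methyl RC-acyl ester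
Conditions: DDQ (1.5 equiv), CH2Cl2–pH 7 buffer (10:1), 0 °C → rt
Reagents that add atoms: none
Why: Oxidative cleavage of the PMB ether by DDQ; water intercepts the oxocarbenium ion before the hindered tertiary hydroxyl can, and silyl ethers, alkenes and the ester are not affected.

Step 23
Reactants: 31 [(1S,2R,3R,4R)-3-ethenyl-1-hydroxy-2-(hydroxymethyl)-4-(propan-2-yl)cyclohexyl]methyl RC-acyl ester
Product: 33 (1S,2S,5R,6R)-6-ethenyl-2-hydroxy-5-(propan-2-yl)-2-[(RC-acyloxy)methyl]cyclohexane-1-carboxylic acid, via aldehyde 32 (not isolated)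
Conditions: TEMPO (0.2 equiv), PhI(OAc)2 (2.5 equiv), MeCN–H2O (1:1), rt
Reagents that add atoms: water, O
Why: Oxoammonium (TEMPO) oxidation of the only primary alcohol to the acid through the hydrate of aldehyde 32; the tertiary alcohol cannot be oxidized, and the C9 CH2O group is already acylated, so no γ-lactone can form.

Step 24
Reactants: 33 (1S,2S,5R,6R)-6-ethenyl-2-hydroxy-5-(propan-2-yl)-2-[(RC-acyloxy)methyl]cyclohexane-1-carboxylic acid
Product: 34 2-(tert-butoxycarbonyl)prop-2-en-1-yl (1S,2S,5R,6R)-6-ethenyl-2-hydroxy-5-(propan-2-yl)-2-[(RC-acyloxy)methyl]cyclohexane-1-carboxylate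
Conditions: tert-butyl 2-(bromomethyl)prop-2-enoate (1.5 equiv), KHCO3 (2 equiv), DMF, rt
Reagents that add atoms: tert-butyl 2-(bromomethyl)prop-2-enoate, C=C(CBr)C(=O)OC(C)(C)C
Why: Carboxylate alkylation with an activated allylic bromide; direct and allylic (SN2') substitution give the same product, and hydrogencarbonate is too weak a base to trigger retro-aldol cleavage of the β-hydroxy ester.

Step 25
Reactants: 34 2-(tert-butoxycarbonyl)prop-2-en-1-yl (1S,2S,5R,6R)-6-ethenyl-2-hydroxy-5-(propan-2-yl)-2-[(RC-acyloxy)methyl]cyclohexane-1-carboxylate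
Product: 35 tert-butyl (5aS,6R,9S,9aS)-9-hydroxy-1-oxo-6-(propan-2-yl)-9-[(RC-acyloxy)methyl]-1,3,5a,6,7,8,9,9a-octahydro-2-benzoxepine-4-carboxylate
Conditions: second-generation Hoveyda–Grubbs catalyst (H2IMes)Cl2Ru=CH(C6H4-2-OiPr) (10 mol %), PhMe (2 mM), 80 °C
Reagents that add atoms: none
Why: Ring-closing metathesis between the vinyl group and the 1,1-disubstituted acrylate closes the seven-membered lactone; the ring enforces the geometry in which the ring A carbon is cis to the CH2O group, and the trisubstituted alkenes of the ring C half are too hindered to take part.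

Step 26
Reactants: 35 tert-butyl (5aS,6R,9S,9aS)-9-hydroxy-1-oxo-6-(propan-2-yl)-9-[(RC-acyloxy)methyl]-1,3,5a,6,7,8,9,9a-octahydro-2-benzoxepine-4-carboxylate
Product: 36 (5aS,6R,9S,9aS)-9-hydroxy-9-[({(2E)-2-(hydroxymethyl)-3-[(1R,6R)-3-(hydroxymethyl)-6-(propan-2-yl)cyclohex-2-en-1-yl]prop-2-enoyl}oxy)methyl]-1-oxo-6-(propan-2-yl)-1,3,5a,6,7,8,9,9a-octahydro-2-benzoxepine-4-carboxylic acid
Conditions: CF3CO2H–CH2Cl2 (1:3), H2O (10 equiv), 0 °C → rt; aq NaHCO3, then pH 4 and extraction
Reagents that add atoms: none
Why: Acidolysis cleaves the tert-butyl ester (loss of 2-methylpropene) and hydrolyses both primary TBS ethers; the tertiary alcohol is flanked by electron-withdrawing groups and should not ionize, and the bicarbonate wash cleaves any trifluoroacetate esters.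

## Compound list

1 | methyl 5-methoxy-3-oxopentanoate | COCCC(=O)CC(=O)OC | starting material
2 | methyl 3-oxopent-4-enoate | C=CC(=O)CC(=O)OC | intermediate
3 | (2E)-4-oxopent-2-enoic acid | CC(=O)/C=C/C(=O)O | starting material
4 | benzyl (2E)-4-oxopent-2-enoate | CC(=O)/C=C/C(=O)OCc1ccccc1 | intermediate
5 | benzyl (2R)-2-(1-methoxy-1,3-dioxopent-4-en-2-yl)-4-oxopentanoate (epimers at the keto ester carbon) | C=CC(=O)C(C(=O)OC)[C@@H](CC(C)=O)C(=O)OCc1ccccc1 | intermediate (not isolated)
6 | 1-benzyl 2-methyl (1R,2S,6S)-6-acetyl-3-oxocyclohexane-1,2-dicarboxylate | CC(=O)[C@H]1CCC(=O)[C@@H](C(=O)OC)[C@@H]1C(=O)OCc1ccccc1 | intermediate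
7 | 1-benzyl 2-methyl (1R,2S,6S)-3-oxo-6-(prop-1-en-2-yl)cyclohexane-1,2-dicarboxylate | CC(=C)[C@H]1CCC(=O)[C@@H](C(=O)OC)[C@@H]1C(=O)OCc1ccccc1 | intermediate
8 | 7-benzyl 6-methyl (6S,7R,8S)-8-(prop-1-en-2-yl)-1,4-dioxaspiro[4.5]decane-6,7-dicarboxylate | CC(=C)[C@H]1CCC2(OCCO2)[C@@H](C(=O)OC)[C@@H]1C(=O)OCc1ccccc1 | intermediate
9 | (6S,7R,8R)-6-(methoxycarbonyl)-8-(propan-2-yl)-1,4-dioxaspiro[4.5]decane-7-carboxylic acid | CC(C)[C@H]1CCC2(OCCO2)[C@@H](C(=O)OC)[C@@H]1C(=O)O | intermediate
10 | (6R,7R,8R)-6-(hydroxymethyl)-8-(propan-2-yl)-1,4-dioxaspiro[4.5]decane-7-carboxylic acid | CC(C)[C@H]1CCC2(OCCO2)[C@@H](CO)[C@@H]1C(=O)O | intermediate (not isolated)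
11 | (3aR,7R,7aR)-4,4-(ethane-1,2-diyldioxy)-7-(propan-2-yl)hexahydro-2-benzofuran-1(3H)-one (trans-fused lactone) | CC(C)[C@H]1CCC2(OCCO2)[C@@H]3[C@@H]1C(=O)OC3 | intermediate
12 | (3aR,7R,7aR)-4,4-(ethane-1,2-diyldioxy)-7-(propan-2-yl)octahydro-2-benzofuran-1-ol (both C1 epimers) | CC(C)[C@H]1CCC2(OCCO2)[C@@H]3[C@@H]1C(O)OC3 | intermediate
13 | [(6R,7R,8R)-7-ethenyl-8-(propan-2-yl)-1,4-dioxaspiro[4.5]decan-6-yl]methanol | CC(C)[C@H]1CCC2(OCCO2)[C@@H](CO)[C@@H]1C=C | intermediate
14 | (6R,7R,8R)-7-ethenyl-6-{[(4-methoxyphenyl)methoxy]methyl}-8-(propan-2-yl)-1,4-dioxaspiro[4.5]decane | CC(C)[C@H]1CCC2(OCCO2)[C@@H](COCc3ccc(OC)cc3)[C@@H]1C=C | intermediate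
15 | (2R,3R,4R)-3-ethenyl-2-{[(4-methoxyphenyl)methoxy]methyl}-4-(propan-2-yl)cyclohexan-1-one | CC(C)[C@H]1CCC(=O)[C@@H](COCc2ccc(OC)cc2)[C@@H]1C=C | intermediate
16 | (3S,4R,5R,6R)-5-ethenyl-4-{[(4-methoxyphenyl)methoxy]methyl}-6-(propan-2-yl)-1-oxaspiro[2.5]octane | CC(C)[C@H]1CC[C@@]2(CO2)[C@@H](COCc3ccc(OC)cc3)[C@@H]1C=C | intermediate
17 | 3-methylbutanal | CC(C)CC=O | starting material
18 | but-3-en-2-one | CC(=O)C=C | starting material
19 | (2R)-5-oxo-2-(propan-2-yl)hexanal | CC(C)[C@H](C=O)CCC(C)=O | intermediate
20 | (4R)-3-hydroxy-4-(propan-2-yl)cyclohexan-1-one (both C3 epimers) | CC(C)[C@H]1CCC(=O)CC1O | intermediate (not isolated)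
21 | (4R)-4-(propan-2-yl)cyclohex-2-en-1-one | CC(C)[C@H]1CCC(=O)C=C1 | intermediate
22 | bromomagnesium (3R,4R)-3-ethenyl-4-(propan-2-yl)cyclohex-1-en-1-olate | C=C[C@H]1C=C(O[Mg]Br)CC[C@@H]1C(C)C | intermediate (not isolated)
23 | (3R,4R)-3-ethenyl-4-(propan-2-yl)cyclohex-1-en-1-yl trifluoromethanesulfonate | C=C[C@H]1C=C(OS(=O)(=O)C(F)(F)F)CC[C@@H]1C(C)C | intermediate
24 | (3R,4R)-3-(1,2-dihydroxyethyl)-4-(propan-2-yl)cyclohex-1-en-1-yl trifluoromethanesulfonate (both carbinol epimers) | OCC(O)[C@H]1C=C(OS(=O)(=O)C(F)(F)F)CC[C@@H]1C(C)C | intermediate (not isolated)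
25 | (3R,4R)-3-formyl-4-(propan-2-yl)cyclohex-1-en-1-yl trifluoromethanesulfonate | O=C[C@H]1C=C(OS(=O)(=O)C(F)(F)F)CC[C@@H]1C(C)C | intermediate
26 | methyl (2Z)-2-bromo-3-[(1R,6R)-6-(propan-2-yl)-3-(trifluoromethanesulfonyloxy)cyclohex-2-en-1-yl]prop-2-enoate | COC(=O)/C(Br)=C/[C@H]1C=C(OS(=O)(=O)C(F)(F)F)CC[C@@H]1C(C)C | intermediate
27 | methyl (2E)-2-(hydroxymethyl)-3-[(1R,6R)-3-(hydroxymethyl)-6-(propan-2-yl)cyclohex-2-en-1-yl]prop-2-enoate | COC(=O)/C(CO)=C/[C@H]1C=C(CO)CC[C@@H]1C(C)C | intermediate
28 | methyl (2E)-2-({[tert-butyl(dimethyl)silyl]oxy}methyl)-3-[(1R,6R)-3-({[tert-butyl(dimethyl)silyl]oxy}methyl)-6-(propan-2-yl)cyclohex-2-en-1-yl]prop-2-enoate | COC(=O)/C(CO[Si](C)(C)C(C)(C)C)=C/[C@H]1C=C(CO[Si](C)(C)C(C)(C)C)CC[C@@H]1C(C)C | intermediate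
29 | (2E)-2-({[tert-butyl(dimethyl)silyl]oxy}methyl)-3-[(1R,6R)-3-({[tert-butyl(dimethyl)silyl]oxy}methyl)-6-(propan-2-yl)cyclohex-2-en-1-yl]prop-2-enoic acid | OC(=O)/C(CO[Si](C)(C)C(C)(C)C)=C/[C@H]1C=C(CO[Si](C)(C)C(C)(C)C)CC[C@@H]1C(C)C | intermediate
30 | [(1S,2R,3R,4R)-3-ethenyl-1-hydroxy-2-{[(4-methoxyphenyl)methoxy]methyl}-4-(propan-2-yl)cyclohexyl]methyl ester of acid 29 | CC(C)[C@H]1CC[C@@](O)(COC(=O)/C(CO[Si](C)(C)C(C)(C)C)=C/[C@H]2C=C(CO[Si](C)(C)C(C)(C)C)CC[C@@H]2C(C)C)[C@@H](COCc2ccc(OC)cc2)[C@@H]1C=C | intermediate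
31 | [(1S,2R,3R,4R)-3-ethenyl-1-hydroxy-2-(hydroxymethyl)-4-(propan-2-yl)cyclohexyl]methyl ester of acid 29 | CC(C)[C@H]1CC[C@@](O)(COC(=O)/C(CO[Si](C)(C)C(C)(C)C)=C/[C@H]2C=C(CO[Si](C)(C)C(C)(C)C)CC[C@@H]2C(C)C)[C@@H](CO)[C@@H]1C=C | intermediate
32 | [(1S,2S,3R,4R)-3-ethenyl-2-formyl-1-hydroxy-4-(propan-2-yl)cyclohexyl]methyl ester of acid 29 | CC(C)[C@H]1CC[C@@](O)(COC(=O)/C(CO[Si](C)(C)C(C)(C)C)=C/[C@H]2C=C(CO[Si](C)(C)C(C)(C)C)CC[C@@H]2C(C)C)[C@@H](C=O)[C@@H]1C=C | intermediate (not isolated)
33 | (1S,2S,5R,6R)-6-ethenyl-2-hydroxy-5-(propan-2-yl)-2-[(RC-acyloxy)methyl]cyclohexane-1-carboxylic acid | CC(C)[C@H]1CC[C@@](O)(COC(=O)/C(CO[Si](C)(C)C(C)(C)C)=C/[C@H]2C=C(CO[Si](C)(C)C(C)(C)C)CC[C@@H]2C(C)C)[C@@H](C(=O)O)[C@@H]1C=C | intermediate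
34 | 2-(tert-butoxycarbonyl)prop-2-en-1-yl (1S,2S,5R,6R)-6-ethenyl-2-hydroxy-5-(propan-2-yl)-2-[(RC-acyloxy)methyl]cyclohexane-1-carboxylate | CC(C)[C@H]1CC[C@@](O)(COC(=O)/C(CO[Si](C)(C)C(C)(C)C)=C/[C@H]2C=C(CO[Si](C)(C)C(C)(C)C)CC[C@@H]2C(C)C)[C@@H](C(=O)OCC(=C)C(=O)OC(C)(C)C)[C@@H]1C=C | intermediate
35 | tert-butyl (5aS,6R,9S,9aS)-9-hydroxy-1-oxo-6-(propan-2-yl)-9-[(RC-acyloxy)methyl]-1,3,5a,6,7,8,9,9a-octahydro-2-benzoxepine-4-carboxylate | CC(C)[C@H]1CC[C@@](O)(COC(=O)/C(CO[Si](C)(C)C(C)(C)C)=C/[C@H]2C=C(CO[Si](C)(C)C(C)(C)C)CC[C@@H]2C(C)C)[C@H]2C(=O)OCC(C(=O)OC(C)(C)C)=C[C@H]12 | intermediate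
36 | (5aS,6R,9S,9aS)-9-hydroxy-9-[({(2E)-2-(hydroxymethyl)-3-[(1R,6R)-3-(hydroxymethyl)-6-(propan-2-yl)cyclohex-2-en-1-yl]prop-2-enoyl}oxy)methyl]-1-oxo-6-(propan-2-yl)-1,3,5a,6,7,8,9,9a-octahydro-2-benzoxepine-4-carboxylic acid | CC(C)[C@H]1CC[C@@](O)(COC(=O)/C(=C/[C@H]2C=C(CO)CC[C@@H]2C(C)C)CO)[C@H]2C(=O)OCC(C(=O)O)=C[C@H]12 | target

## Step count and least certain steps

Total step count: 26. Longest linear sequence: 17 steps (steps 1, 3 to 12 and 21 to 26; the ring C branch, steps 13 to 20, is eight steps and joins at step 21).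

**Step 3 (key step, proposed new method).** The likely failures are three. Self-condensation of vinyl keto ester 2 may outrun the cross-addition, because its own vinyl ketone is an unhindered acceptor. Enantiofacial discrimination by the thiourea may be poor with an acyclic keto enoate. The enantiomeric purity may erode through retro-Michael opening once carbonate is present. The fallback uses known chemistry and sets out from 2 and 4: the established racemic carbonate-mediated double Michael annulation gives racemic 6, which is taken through steps 4 to 6 unchanged to racemic 9. This carboxylic acid is resolved by crystallization of its salt with 1-phenylethan-1-amine, the 1-phenylethan-1-aminium carboxylate F1 (the amine is used as the single enantiomer whose salt with (6S,7R,8R)-9 crystallizes first). Acidification of F1 returns to the route at 9.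

**Step 21.** The conjugated carboxylate is a weak nucleophile and the epoxide CH2 is neopentyl-like, so slow opening with thermal loss of silyl groups or acyl transfer is the main risk. The fallback sets out from 16: hydroxide opening (KOH, DMSO–H2O, 100 °C) at the same CH2 carbon gives the diol (1S,2R,3R,4R)-3-ethenyl-1-(hydroxymethyl)-2-{[(4-methoxyphenyl)methoxy]methyl}-4-(propan-2-yl)cyclohexan-1-ol F2. Its primary hydroxyl is acylated selectively with 29 by Yamaguchi esterification (2,4,6-trichlorobenzoyl chloride, Et3N, DMAP), which comes back to the route at 30.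

**Step 17 (with step 16).** Aldehyde 25 is α-branched and β,γ-unsaturated. Epimerization at C1' or migration of the double bond during its formation, slow reaction of the hindered aldehyde with the stabilized ylide, and incomplete Z selectivity are the risks. The fallback avoids the aldehyde and sets out from 23: cross-metathesis of the vinyl group with commercial methyl 2-(hydroxymethyl)prop-2-enoate under the second-generation Hoveyda–Grubbs catalyst (the enol triflate alkene is inert) gives methyl (2E)-2-(hydroxymethyl)-3-[(1S,6R)-6-(propan-2-yl)-3-(trifluoromethanesulfonyloxy)cyclohex-2-en-1-yl]prop-2-enoate F3 as the thermodynamic isomer. A single Stille hydroxymethylation of the triflate then comes back to the route at 27.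

**Step 25.** The ester linker prefers the extended conformation and the vinyl group is flanked by two substituted ring carbons, so slow cyclization with catalyst decay and intermolecular metathesis is the risk. The fallback separates the two events and sets out from 33: cross-metathesis of the vinyl group with an excess of commercial tert-butyl 2-(hydroxymethyl)prop-2-enoate gives the seco acid (1S,2S,5R,6S)-6-[(1E)-3-tert-butoxy-2-(hydroxymethyl)-3-oxoprop-1-en-1-yl]-2-hydroxy-5-(propan-2-yl)-2-[(RC-acyloxy)methyl]cyclohexane-1-carboxylic acid F4. Yamaguchi macrolactonization onto the allylic hydroxyl comes back to the route at 35.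

**Step 26.** Cleavage of the tert-butyl ester needs prolonged acid, under which the primary allylic alcohols may ionize and the β-hydroxy lactone may dehydrate or shift its acyl group. The fallback changes the ester and sets out from 33. The acid is alkylated with 2-(trimethylsilyl)ethyl 2-(bromomethyl)prop-2-enoate F5 (from 2-(bromomethyl)prop-2-enoic acid and 2-(trimethylsilyl)ethanol with a carbodiimide) to give the 2-(trimethylsilyl)ethyl analogue of 34, F6. Ring-closing metathesis as in step 25 gives the 2-(trimethylsilyl)ethyl analogue of 35, F7. One treatment of F7 with tris(dimethylamino)sulfonium difluorotrimethylsilicate in DMF removes all three silicon-based groups under nearly neutral conditions and arrives at 36.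

## Further compounds

F1 | step 3 | 1-phenylethan-1-aminium (6S,7R,8R)-6-(methoxycarbonyl)-8-(propan-2-yl)-1,4-dioxaspiro[4.5]decane-7-carboxylate (the cation, a single enantiomer, is drawn without its configuration) | CC(C)[C@H]1CCC2(OCCO2)[C@@H](C(=O)OC)[C@@H]1C(=O)[O-].CC([NH3+])c1ccccc1
F2 | step 21 | (1S,2R,3R,4R)-3-ethenyl-1-(hydroxymethyl)-2-{[(4-methoxyphenyl)methoxy]methyl}-4-(propan-2-yl)cyclohexan-1-ol | CC(C)[C@H]1CC[C@@](O)(CO)[C@@H](COCc2ccc(OC)cc2)[C@@H]1C=C
F3 | step 17 | methyl (2E)-2-(hydroxymethyl)-3-[(1S,6R)-6-(propan-2-yl)-3-(trifluoromethanesulfonyloxy)cyclohex-2-en-1-yl]prop-2-enoate | COC(=O)/C(CO)=C/[C@H]1C=C(OS(=O)(=O)C(F)(F)F)CC[C@@H]1C(C)C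
F4 | step 25 | (1S,2S,5R,6S)-6-[(1E)-3-tert-butoxy-2-(hydroxymethyl)-3-oxoprop-1-en-1-yl]-2-hydroxy-5-(propan-2-yl)-2-[(RC-acyloxy)methyl]cyclohexane-1-carboxylic acid | CC(C)[C@H]1CC[C@@](O)(COC(=O)/C(CO[Si](C)(C)C(C)(C)C)=C/[C@H]2C=C(CO[Si](C)(C)C(C)(C)C)CC[C@@H]2C(C)C)[C@@H](C(=O)O)[C@@H]1/C=C(\CO)C(=O)OC(C)(C)C
F5 | step 26 | 2-(trimethylsilyl)ethyl 2-(bromomethyl)prop-2-enoate | C=C(CBr)C(=O)OCC[Si](C)(C)C
F6 | step 26 | 2-{[2-(trimethylsilyl)ethoxy]carbonyl}prop-2-en-1-yl (1S,2S,5R,6R)-6-ethenyl-2-hydroxy-5-(propan-2-yl)-2-[(RC-acyloxy)methyl]cyclohexane-1-carboxylate | CC(C)[C@H]1CC[C@@](O)(COC(=O)/C(CO[Si](C)(C)C(C)(C)C)=C/[C@H]2C=C(CO[Si](C)(C)C(C)(C)C)CC[C@@H]2C(C)C)[C@@H](C(=O)OCC(=C)C(=O)OCC[Si](C)(C)C)[C@@H]1C=C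
F7 | step 26 | 2-(trimethylsilyl)ethyl (5aS,6R,9S,9aS)-9-hydroxy-1-oxo-6-(propan-2-yl)-9-[(RC-acyloxy)methyl]-1,3,5a,6,7,8,9,9a-octahydro-2-benzoxepine-4-carboxylate | CC(C)[C@H]1CC[C@@](O)(COC(=O)/C(CO[Si](C)(C)C(C)(C)C)=C/[C@H]2C=C(CO[Si](C)(C)C(C)(C)C)CC[C@@H]2C(C)C)[C@H]2C(=O)OCC(C(=O)OCC[Si](C)(C)C)=C[C@H]12
A1 | alternative 1 | (5S,6S,7R,8R)-7-{2-(tert-butoxycarbonyl)-1-[(methoxycarbonyl)oxy]prop-2-en-1-yl}-2,2-dimethyl-8-(propan-2-yl)-1,3-dioxaspiro[4.5]decane-6-carboxylic acid (either carbinol epimer) | CC(C)[C@H]1CC[C@@]2(COC(C)(C)O2)[C@@H](C(=O)O)[C@@H]1C(OC(=O)OC)C(=C)C(=O)OC(C)(C)C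
A2 | alternative 1 | tert-butyl (5aS,6R,9S,9aS)-2',2'-dimethyl-1-oxo-6-(propan-2-yl)-3,5a,6,7,8,9a-hexahydro-1H-spiro[2-benzoxepine-9,4'-[1,3]dioxolane]-4-carboxylate | CC(C)[C@H]1CC[C@@]2(COC(C)(C)O2)[C@H]3C(=O)OCC(C(=O)OC(C)(C)C)=C[C@H]13
A3 | alternative 2 | tert-butyl (7R,9E)-8-[(methoxycarbonyl)oxy]-2,4-dioxo-7-(propan-2-yl)oxacycloundec-9-ene-10-carboxylate (either C8 epimer) | O=C1CC(=O)OC/C(C(=O)OC(C)(C)C)=C\C(OC(=O)OC)[C@@H](C(C)C)CC1
A4 | alternative 2 | tert-butyl (5aS,6R,9aS)-1,9-dioxo-6-(propan-2-yl)-1,3,5a,6,7,8,9,9a-octahydro-2-benzoxepine-4-carboxylate | CC(C)[C@H]1CCC(=O)[C@H]2C(=O)OCC(C(=O)OC(C)(C)C)=C[C@H]12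
A5 | alternative 3 | (1E,3E)-5-methylhexa-1,3-dien-1-yl acetate | CC(C)/C=C/C=C/OC(C)=O
A6 | alternative 3 | ethyl (2E)-4-oxobut-2-enoate | CCOC(=O)/C=C/C=O
A7 | alternative 3 | ethyl (1R,2S,3R,6S)-3-(acetyloxy)-2-formyl-6-(propan-2-yl)cyclohex-4-ene-1-carboxylate | CC(C)[C@H]1C=C[C@@H](OC(C)=O)[C@@H](C=O)[C@@H]1C(=O)OCC
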